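## Retrosynthetic overview

- **Numbering and feature.** Dihydronaphthalene numbering is used: ring A is the fused catechol ring, ring B the dihydro ring, ring C the aryl group on C2. C1, C2 and C3 with their two carboxyl carbons form a 3-arylglutarate. Its C1 arm is bonded to ring A at C8a, and its C3 arm reaches ring A at C4a through C4.
- **End game.** The eight benzyl ethers come off last with BCl3. One (S)-aryl-lactate supplies both side chains: acyl transfer with retention at the C3 carboxyl group gives S, and Mitsunobu inversion at the C1 carboxyl group gives R.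
- **Ring formation.** Ring B is the only ring that is made. It closes at C1–C8a by palladium-catalysed arylation of a tert-butyl ester enolate with the ring A bromide, and C1 is then set by kinetic protonation of the cyclic enolate.
- **Precursor.** C3=C4 comes from an aldol condensation of a glutarate hemiester dianion with 3,4-bis(benzyloxy)-2-bromobenzaldehyde. C2 comes from alkaloid-catalysed alcoholysis of the prochiral 3-arylglutaric anhydride.

Key step: step 10

Assumption: the quinine-series catalyst is taken to deliver the alcohol to the same enantiotopic carbonyl group as with other 3-substituted glutaric anhydrides, which here means the R hemiester; the configuration is to be proven by X-ray analysis of a bromine-containing successor, and the quinidine-series pseudoenantiomer reverses the sense if needed.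

## Route

Step 1
Reactants: 1 3,4-bis(benzyloxy)benzaldehyde; 2 ethyl acetoacetate
Product: 4 cyclic ketol diethyl 2-[3,4-bis(benzyloxy)phenyl]-4-hydroxy-4-methyl-6-oxocyclohexane-1,3-dicarboxylate (racemic diastereomer mixture), via open-chain bis-adduct 3 (not isolated)
Conditions: 2 (2.1 equiv), piperidine (cat.), EtOH, rt
Reagents that add atoms: none
Why: Knoevenagel condensation followed by Michael addition of a second acetoacetate gives 3, which closes by intramolecular aldol addition to the crystalline ketol 4; all its stereocentres are erased in step 2.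

Step 2
Reactants: 4 cyclic ketol
Product: 5 3-[3,4-bis(benzyloxy)phenyl]pentanedioic acid
Conditions: KOH (aq., large excess), EtOH, reflux; then HCl (aq.), 0 °C
Reagents that add atoms: potassium hydroxide [K+].[OH-] (oxygen of the two carboxyl groups)
Why: Hot concentrated alkali reverses the aldol, removes both acetyl groups by retro-Claisen cleavage and saponifies both esters, the standard entry to 3-arylglutaric acids, and aryl benzyl ethers are inert to it.

Step 3
Reactants: 5 3-[3,4-bis(benzyloxy)phenyl]pentanedioic acid
Product: 6 4-[3,4-bis(benzyloxy)phenyl]oxane-2,6-dione (3-arylglutaric anhydride)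
Conditions: Ac2O, reflux
Reagents that add atoms: none
Why: Dehydrative cyclisation by acyl exchange with acetic anhydride gives the six-membered cyclic anhydride, which is prochiral with a mirror plane through the future C2.

Step 4
Reactants: 6 3-arylglutaric anhydride
Product: 7 (3R)-3-[3,4-bis(benzyloxy)phenyl]-5-oxo-5-[2-(trimethylsilyl)ethoxy]pentanoic acid
Conditions: Me3SiCH2CH2OH (5 equiv), (DHQ)2AQN (hydroquinine anthraquinone-1,4-diyl diether, 30 mol %), MTBE/toluene, −30 °C; 1 M HCl wash; optical purity raised if needed by crystallising the salt with enantiopure 1-phenylethylamine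
Reagents that add atoms: 2-(trimethylsilyl)ethanol C[Si](C)(C)CCO
Why: In this alkaloid-catalysed desymmetrising alcoholysis the quinuclidine nitrogen activates the alcohol as a general base inside the chiral pocket, so one of the two enantiotopic carbonyl groups is attacked; this sets C2, puts the fluoride-labile ester on the future C3 arm and leaves the free acid on the future C1 arm.

Step 5
Reactants: 8 2-bromo-3-hydroxy-4-methoxybenzaldehyde (2-bromoisovanillin)
Product: 9 2-bromo-3,4-dihydroxybenzaldehyde
Conditions: BBr3, CH2Cl2, −78 °C to rt; H2O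
Reagents that add atoms: none
Why: In this Lewis-acid ether cleavage boron binds the methoxy oxygen and bromide removes the methyl group by SN2 attack, while the aldehyde and the aryl bromide are untouched.

Step 6
Reactants: 9 2-bromo-3,4-dihydroxybenzaldehyde
Product: 10 3,4-bis(benzyloxy)-2-bromobenzaldehyde
Conditions: BnBr (2.3 equiv), K2CO3, DMF, 50 °C
Reagents that add atoms: benzyl bromide BrCc1ccccc1
Why: Williamson ether synthesis on both phenoxides gives the ring A building block, with bromine on the future C8a and the aldehyde carbon as the future C4.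

Step 7
Reactants: 7 (R)-hemiester; 10 3,4-bis(benzyloxy)-2-bromobenzaldehyde
Product: 12 aldol adduct (3R)-3-[3,4-bis(benzyloxy)phenyl]-4-{[3,4-bis(benzyloxy)-2-bromophenyl](hydroxy)methyl}-5-oxo-5-[2-(trimethylsilyl)ethoxy]pentanoic acid (epimer mixture at the two new centres), via dilithio dianion 11 (not isolated)
Conditions: LiN(i-Pr)2 (2.15 equiv), THF, −78 °C; 10, −78 °C; AcOH, −78 °C
Reagents that add atoms: none
Why: In this dianion aldol addition the first equivalent of amide forms the carboxylate, which shields its own alpha position, so the second deprotonates only next to the ester (future C3) and the enolate adds to the aldehyde to form C3–C4; the two new centres vanish in step 8 and C2–H is not acidic.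

Step 8
Reactants: 12 aldol adduct
Product: 14 (3S,4E)-3-[3,4-bis(benzyloxy)phenyl]-4-{[3,4-bis(benzyloxy)-2-bromophenyl]methylidene}-5-oxo-5-[2-(trimethylsilyl)ethoxy]pentanoic acid, via delta-lactone 13 (not isolated)
Conditions: i-PrN=C=Ni-Pr (1.05 equiv), DMAP (cat.), CH2Cl2, 0 °C to rt; then DBU (3 equiv), rt; aq. citric acid; E isomer purified by crystallisation or chromatography
Reagents that add atoms: none
Why: Carbodiimide lactonisation turns the C4 oxygen into a carboxylate leaving group and blocks retro-aldol cleavage, and DBU then opens the lactone by E1cB elimination as in the second half of a Stobbe condensation; allylic strain in the ester enolate holds ring A away from the ester, so the E alkene (ring A cis to C2) should prevail from every diastereomer.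

Step 9
Reactants: 14 (E)-alkylidene hemiester
Product: 15 5-tert-butyl 1-[2-(trimethylsilyl)ethyl] (2E,3S)-3-[3,4-bis(benzyloxy)phenyl]-2-{[3,4-bis(benzyloxy)-2-bromophenyl]methylidene}pentanedioate
Conditions: Cl3CC(=NH)Ot-Bu (2.5 equiv), CH2Cl2/cyclohexane, rt
Reagents that add atoms: tert-butyl 2,2,2-trichloroacetimidate CC(C)(C)OC(=N)C(Cl)(Cl)Cl
Why: Trichloroacetimidate esterification, in which the acid protonates the imidate and receives the tert-butyl group, runs under near-neutral conditions that spare the silylethyl ester, the benzyl ethers and the alkene geometry.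

Step 10
Reactants: 15 bromo diester (cyclisation precursor)
Product: 18 cis core 1-tert-butyl 3-[2-(trimethylsilyl)ethyl] (1S,2S)-7,8-bis(benzyloxy)-2-[3,4-bis(benzyloxy)phenyl]-1,2-dihydronaphthalene-1,3-dicarboxylate, via acyclic lithium enolate 16 (not isolated), via cyclic lithium enolate 17 (not isolated)
Conditions: LiN(SiMe3)2 (2.4 equiv), Pd(dba)2 (5 mol %), P(t-Bu)3 (6 mol %), toluene, 0 °C to 40 °C, argon; then −78 °C, 2,6-di-tert-butyl-4-methylphenol (3 equiv) in THF; then AcOH, −78 °C
Reagents that add atoms: none
Why: LiN(SiMe3)2 removes a proton from the C1 methylene beside the tert-butyl ester to give 16, zerovalent palladium bearing P(t-Bu)3 inserts into the hindered C8a–Br bond, the tethered enolate replaces bromide on divalent palladium and C–C reductive elimination forges C1–C8a. The closest known reaction type is the palladium-catalysed intramolecular alpha-arylation of ester enolates with aryl bromides, which is established for six-membered rings. Ring B closes as a six-membered carbocycle by reductive elimination from a seven-membered palladacycle with the enolate double bond outside the new ring (enolexo mode), and the E geometry of C3=C4 already holds C2 and ring A on the same side so that C1 can reach C8a. The doubly activated C1–H of the product is removed at once by the second equivalent of base, so C1 is planar in 17 and is set only on the quench: allylic strain against the ketene acetal at C1 and the ester at C3 forces ring C on C2 into a pseudoaxial position over one face, the hindered phenol delivers its proton to the open face, and the ester ends cis to ring C (1S). C2 passes through unchanged because a second deprotonation next to an enolate carbon is disfavoured and because the planar allyl anion that loss of C2–H would need is blocked by the crowding around C2–C3=C4. The step needs arylation to outrun beta-hydride elimination towards C2, debromination and direct arylation of the C8 benzyl ether, which the bulky electron-rich phosphine and the low temperature secure, while the tert-butyl group suppresses Claisen condensation and attack of C1 on the C3 ester or on C4 would give strained four-membered rings.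

Step 11
Reactants: 18 cis core
Product: 19 (1S,2S)-7,8-bis(benzyloxy)-2-[3,4-bis(benzyloxy)phenyl]-1-(tert-butoxycarbonyl)-1,2-dihydronaphthalene-3-carboxylic acid
Conditions: (Me2N)3S[Me3SiF2] (TASF, 2.5 equiv), DMF, 0 °C; then 0.1 M HCl, 0 °C
Reagents that add atoms: none
Why: In this silylethyl ester cleavage fluoride attacks silicon and triggers fragmentation to ethene and the carboxylate; the weakly basic difluorosilicate at 0 °C is chosen so that the acidic C1–H of the less stable cis isomer is not exchanged, and the tert-butyl ester is inert.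

Step 12
Reactants: 20 4-bromo-1,2-bis(benzyloxy)benzene; 21 methyl (2S)-oxirane-2-carboxylate (methyl (S)-glycidate)
Product: 23 methyl (2S)-3-[3,4-bis(benzyloxy)phenyl]-2-hydroxypropanoate, via aryl Grignard reagent 22 (not isolated)
Conditions: 20 (1.4 equiv), Mg, THF, 40 °C; then CuI (10 mol %), 21, THF, −40 °C; 1 M HCl, 0 °C
Reagents that add atoms: none
Why: Copper-catalysed ring opening of a glycidic ester by an aryl Grignard reagent occurs at the unsubstituted epoxide carbon faster than at the ester, so the C2–O bond and the S configuration of 21 are kept.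

Step 13
Reactants: 19 C3 acid; 23 (S)-lactate
Product: 24 1-tert-butyl 3-{(2S)-3-[3,4-bis(benzyloxy)phenyl]-1-methoxy-1-oxopropan-2-yl} (1S,2S)-7,8-bis(benzyloxy)-2-[3,4-bis(benzyloxy)phenyl]-1,2-dihydronaphthalene-1,3-dicarboxylate
Conditions: i-PrN=C=Ni-Pr, DMAP (0.1 equiv), CH2Cl2, 0 °C to rt
Reagents that add atoms: none
Why: In this Steglich esterification the conjugated C3 acid is activated and the lactate reacts through its oxygen, so the carbinol carbon stays S, and catalytic DMAP at low temperature is too weak a base to exchange C1–H.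

Step 14
Reactants: 24 C3 lactate ester
Product: 25 (1S,2S)-7,8-bis(benzyloxy)-2-[3,4-bis(benzyloxy)phenyl]-3-({(2S)-3-[3,4-bis(benzyloxy)phenyl]-1-methoxy-1-oxopropan-2-yl}oxycarbonyl)-1,2-dihydronaphthalene-1-carboxylic acid
Conditions: CF3CO2H/CH2Cl2 (1:3), anisole (10 equiv), 0 °C
Reagents that add atoms: none
Why: Acidolysis of the tert-butyl ester proceeds by alkyl–oxygen ionisation (AAL1), anisole traps the cation before it can alkylate the electron-rich rings, and the cold acidic medium leaves C1, the methyl ester and the benzyl ethers alone.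

Step 15
Reactants: 25 C1 acid; 23 (S)-lactate
Product: 26 octabenzyl ether of the target (1S,2S core with S side chain on the C3 carboxyl group and R side chain on the C1 carboxyl group)
Conditions: PPh3, DIAD, toluene, 0 °C to rt
Reagents that add atoms: none
Why: In the Mitsunobu reaction the hydroxyl group of 23 is activated as an oxyphosphonium ion and displaced by the C1 carboxylate in an SN2 process with inversion to give the R side chain, and because the C1 acyl group is never activated, neither ketene formation nor enolisation can erode the cis C1 centre.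

Step 16
Reactants: 26 octabenzyl ether
Product: 27 target CNP0237075.1, 1-[(2R)-3-(3,4-dihydroxyphenyl)-1-methoxy-1-oxopropan-2-yl] 3-[(2S)-3-(3,4-dihydroxyphenyl)-1-methoxy-1-oxopropan-2-yl] (1S,2S)-2-(3,4-dihydroxyphenyl)-7,8-dihydroxy-1,2-dihydronaphthalene-1,3-dicarboxylate
Conditions: BCl3 (16 equiv), C6HMe5 (24 equiv), CH2Cl2, −78 °C; MeOH/CHCl3 quench; H2O; purification under slightly acidic, air-free conditions
Reagents that add atoms: none
Why: In this Lewis-acid debenzylation BCl3 ionises the aryl benzyl ethers and the non-basic scavenger pentamethylbenzene captures the benzyl cations by Friedel–Crafts reaction, which avoids hydrogenation of C3=C4 and, at −78 °C in acidic medium, spares the four esters and all four stereocentres.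

## Compound list

1 | 3,4-bis(benzyloxy)benzaldehyde | O=Cc1ccc(OCc2ccccc2)c(OCc2ccccc2)c1 | starting material
2 | ethyl acetoacetate | CCOC(=O)CC(C)=O | starting material
3 | diethyl 2,4-diacetyl-3-[3,4-bis(benzyloxy)phenyl]pentanedioate (open-chain bis-adduct, not isolated) | CCOC(=O)C(C(C)=O)C(c1ccc(OCc2ccccc2)c(OCc2ccccc2)c1)C(C(C)=O)C(=O)OCC | intermediate
4 | diethyl 2-[3,4-bis(benzyloxy)phenyl]-4-hydroxy-4-methyl-6-oxocyclohexane-1,3-dicarboxylate (racemic, stereoisomer mixture) | CCOC(=O)C1C(c2ccc(OCc3ccccc3)c(OCc3ccccc3)c2)C(C(=O)OCC)C(C)(O)CC1=O | intermediate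
5 | 3-[3,4-bis(benzyloxy)phenyl]pentanedioic acid | OC(=O)CC(c1ccc(OCc2ccccc2)c(OCc2ccccc2)c1)CC(=O)O | intermediate
6 | 4-[3,4-bis(benzyloxy)phenyl]oxane-2,6-dione | O=C1CC(c2ccc(OCc3ccccc3)c(OCc3ccccc3)c2)CC(=O)O1 | intermediate
7 | (3R)-3-[3,4-bis(benzyloxy)phenyl]-5-oxo-5-[2-(trimethylsilyl)ethoxy]pentanoic acid | OC(=O)C[C@@H](c1ccc(OCc2ccccc2)c(OCc2ccccc2)c1)CC(=O)OCC[Si](C)(C)C | intermediate
8 | 2-bromo-3-hydroxy-4-methoxybenzaldehyde | COc1ccc(C=O)c(Br)c1O | starting material
9 | 2-bromo-3,4-dihydroxybenzaldehyde | O=Cc1ccc(O)c(O)c1Br | intermediate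
10 | 3,4-bis(benzyloxy)-2-bromobenzaldehyde | O=Cc1ccc(OCc2ccccc2)c(OCc2ccccc2)c1Br | intermediate
11 | dilithio carboxylate ester-enolate of 7 (not isolated) | [Li]OC(=O)C[C@@H](c1ccc(OCc2ccccc2)c(OCc2ccccc2)c1)C=C(O[Li])OCC[Si](C)(C)C | intermediate
12 | aldol adduct, R at the aryl-bearing carbon, epimer mixture at the two new centres | OC(=O)C[C@@H](c1ccc(OCc2ccccc2)c(OCc2ccccc2)c1)C(C(=O)OCC[Si](C)(C)C)C(O)c1ccc(OCc2ccccc2)c(OCc2ccccc2)c1Br | intermediate
13 | 2-(trimethylsilyl)ethyl (4R)-2-[3,4-bis(benzyloxy)-2-bromophenyl]-4-[3,4-bis(benzyloxy)phenyl]-6-oxooxane-3-carboxylate (not isolated) | O=C1C[C@@H](c2ccc(OCc3ccccc3)c(OCc3ccccc3)c2)C(C(=O)OCC[Si](C)(C)C)C(c2ccc(OCc3ccccc3)c(OCc3ccccc3)c2Br)O1 | intermediate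
14 | (3S,4E)-alkylidene hemiester acid | OC(=O)C[C@@H](c1ccc(OCc2ccccc2)c(OCc2ccccc2)c1)/C(C(=O)OCC[Si](C)(C)C)=C\c1ccc(OCc2ccccc2)c(OCc2ccccc2)c1Br | intermediate
15 | 5-tert-butyl 1-[2-(trimethylsilyl)ethyl] (2E,3S)-3-[3,4-bis(benzyloxy)phenyl]-2-{[3,4-bis(benzyloxy)-2-bromophenyl]methylidene}pentanedioate | CC(C)(C)OC(=O)C[C@@H](c1ccc(OCc2ccccc2)c(OCc2ccccc2)c1)/C(C(=O)OCC[Si](C)(C)C)=C\c1ccc(OCc2ccccc2)c(OCc2ccccc2)c1Br | intermediate
16 | lithium enolate of the tert-butyl ester of 15 (not isolated) | [Li]OC(OC(C)(C)C)=C[C@@H](c1ccc(OCc2ccccc2)c(OCc2ccccc2)c1)/C(C(=O)OCC[Si](C)(C)C)=C\c1ccc(OCc2ccccc2)c(OCc2ccccc2)c1Br | intermediate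
17 | lithium enolate of 18, planar at C1 (not isolated) | C[Si](C)(C)CCOC(=O)C1=Cc2ccc(OCc3ccccc3)c(OCc3ccccc3)c2C(=C(O[Li])OC(C)(C)C)[C@H]1c1ccc(OCc2ccccc2)c(OCc2ccccc2)c1 | intermediate
18 | 1-tert-butyl 3-[2-(trimethylsilyl)ethyl] (1S,2S)-7,8-bis(benzyloxy)-2-[3,4-bis(benzyloxy)phenyl]-1,2-dihydronaphthalene-1,3-dicarboxylate (cis) | C[Si](C)(C)CCOC(=O)C1=Cc2ccc(OCc3ccccc3)c(OCc3ccccc3)c2[C@@H](C(=O)OC(C)(C)C)[C@H]1c1ccc(OCc2ccccc2)c(OCc2ccccc2)c1 | intermediate
19 | (1S,2S) C3 acid with tert-butyl ester on C1 | OC(=O)C1=Cc2ccc(OCc3ccccc3)c(OCc3ccccc3)c2[C@@H](C(=O)OC(C)(C)C)[C@H]1c1ccc(OCc2ccccc2)c(OCc2ccccc2)c1 | intermediate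
20 | 4-bromo-1,2-bis(benzyloxy)benzene | Brc1ccc(OCc2ccccc2)c(OCc2ccccc2)c1 | starting material
21 | methyl (2S)-oxirane-2-carboxylate | COC(=O)[C@@H]1CO1 | starting material
22 | 3,4-bis(benzyloxy)phenylmagnesium bromide (not isolated) | Br[Mg]c1ccc(OCc2ccccc2)c(OCc2ccccc2)c1 | intermediate
23 | methyl (2S)-3-[3,4-bis(benzyloxy)phenyl]-2-hydroxypropanoate | COC(=O)[C@@H](O)Cc1ccc(OCc2ccccc2)c(OCc2ccccc2)c1 | intermediate
24 | (1S,2S) core, (S)-lactate ester on C3, tert-butyl ester on C1 | COC(=O)[C@H](Cc1ccc(OCc2ccccc2)c(OCc2ccccc2)c1)OC(=O)C1=Cc2ccc(OCc3ccccc3)c(OCc3ccccc3)c2[C@@H](C(=O)OC(C)(C)C)[C@H]1c1ccc(OCc2ccccc2)c(OCc2ccccc2)c1 | intermediate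
25 | (1S,2S) core, (S)-lactate ester on C3, free acid on C1 | COC(=O)[C@H](Cc1ccc(OCc2ccccc2)c(OCc2ccccc2)c1)OC(=O)C1=Cc2ccc(OCc3ccccc3)c(OCc3ccccc3)c2[C@@H](C(=O)O)[C@H]1c1ccc(OCc2ccccc2)c(OCc2ccccc2)c1 | intermediate
26 | octabenzyl ether of the target | COC(=O)[C@H](Cc1ccc(OCc2ccccc2)c(OCc2ccccc2)c1)OC(=O)C1=Cc2ccc(OCc3ccccc3)c(OCc3ccccc3)c2[C@@H](C(=O)O[C@H](Cc2ccc(OCc3ccccc3)c(OCc3ccccc3)c2)C(=O)OC)[C@H]1c1ccc(OCc2ccccc2)c(OCc2ccccc2)c1 | intermediate
27 | CNP0237075.1 | COC(=O)[C@H](Cc1ccc(O)c(O)c1)OC(=O)C1=Cc2ccc(O)c(O)c2[C@@H](C(=O)O[C@H](Cc2ccc(O)c(O)c2)C(=O)OC)[C@H]1c1ccc(O)c(O)c1 | target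

## Step count and risks

Total step count: 16.
Longest linear sequence: 13 (steps 1–4, 7–11, 13–16).

**Steps most likely to fail**

1. **Step 10.**
   - What may go wrong: slow oxidative addition at the doubly ortho-substituted bromide would leave the substrate exposed to amide base. Proton loss at C2 (erosion of enantiopurity, alkene migration), debromination or beta-hydride elimination could then compete. The quench may also show poor facial selectivity.
   - Fallback: it sets out from 15. Kinetic enolisation with LiN(i-Pr)2 at −78 °C and trapping with Me3SiCl gives the tert-butyl trimethylsilyl ketene acetal F1. This is cyclised without free amide base (Pd(dba)2, P(t-Bu)3, ZnF2, DMF, 80 °C), the known arylation of silyl ketene acetals. The ring-closed diester is expected mainly as the trans (1R,2S) diester F2. In a separate operation F2 is deprotonated with LiN(SiMe3)2 at −78 °C to enolate 17 and protonated with the hindered phenol. The fallback comes back to the route at 18.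

2. **Step 11.**
   - What may go wrong: exchange of the acidic C1–H by fluoride, with drift from the cis to the more stable trans arrangement, or sluggish cleavage of the conjugated silylethyl ester under the mild conditions.
   - Fallback: it sets out from 18 and moves the stereodefining protonation behind the deprotection. The ester is cleaved with plain Bu4NF in THF without regard to C1, which gives an acid rich in the trans (1R,2S) acid F3. LiN(SiMe3)2 (3.2 equiv, THF, −78 to −40 °C) converts it into the dilithio carboxylate enolate F4. Quenching at −78 °C with 2,6-di-tert-butyl-4-methylphenol and then AcOH should restore the cis acid by the same shielding by ring C. The fallback comes back to the route at 19.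

3. **Step 4.**
   - What may go wrong: slow, poorly enantioselective opening because the silyl alcohol is bulkier than methanol, with uncatalysed background alcoholysis lowering the optical purity.
   - Fallback: it sets out from 6 and uses the best-precedented nucleophile on the other arm. Methanolysis with the quinidine-series catalyst (DHQD)2AQN gives the (S)-methyl hemiester F5, whose free acid sits on the future C3 arm. Steglich esterification with 2-(trimethylsilyl)ethanol gives the (R)-methyl silylethyl diester F6. SN2 demethylation with LiI in refluxing EtOAc removes only the methyl group. The fallback comes back to the route at 7.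

Further compounds
F1 | step 10 | tert-butyl trimethylsilyl ketene acetal of 15 | C[Si](C)(C)OC(OC(C)(C)C)=C[C@@H](c1ccc(OCc2ccccc2)c(OCc2ccccc2)c1)/C(C(=O)OCC[Si](C)(C)C)=C\c1ccc(OCc2ccccc2)c(OCc2ccccc2)c1Br
F2 | step 10 | trans (1R,2S) diester, C1 epimer of 18 | C[Si](C)(C)CCOC(=O)C1=Cc2ccc(OCc3ccccc3)c(OCc3ccccc3)c2[C@H](C(=O)OC(C)(C)C)[C@H]1c1ccc(OCc2ccccc2)c(OCc2ccccc2)c1
F3 | step 11 | trans (1R,2S) acid, C1 epimer of 19 | OC(=O)C1=Cc2ccc(OCc3ccccc3)c(OCc3ccccc3)c2[C@H](C(=O)OC(C)(C)C)[C@H]1c1ccc(OCc2ccccc2)c(OCc2ccccc2)c1
F4 | step 11 | dilithio carboxylate enolate of 19 | [Li]OC(=O)C1=Cc2ccc(OCc3ccccc3)c(OCc3ccccc3)c2C(=C(O[Li])OC(C)(C)C)[C@H]1c1ccc(OCc2ccccc2)c(OCc2ccccc2)c1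
F5 | step 4 | (3S)-3-[3,4-bis(benzyloxy)phenyl]-5-methoxy-5-oxopentanoic acid | COC(=O)C[C@@H](c1ccc(OCc2ccccc2)c(OCc2ccccc2)c1)CC(=O)O
F6 | step 4 | 1-methyl 5-[2-(trimethylsilyl)ethyl] (3R)-3-[3,4-bis(benzyloxy)phenyl]pentanedioate | COC(=O)C[C@@H](c1ccc(OCc2ccccc2)c(OCc2ccccc2)c1)CC(=O)OCC[Si](C)(C)C
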